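The route disconnects ring A itself and leaves the depside ester in place: C1–C2, C2–C3, C4–C5 and C5–C6 are traced back to methoxyacetylene and an (E)-5-diazo-3-methyl-4-oxopent-2-enoate that is already the ester of ring B. What is exploited is the 1,3-dioxygenation of ring A, hydroxyl on C2 and methoxyl on C4 with C3 between them, next to the carboxyl carbon on C1 and the methyl on C6; a ketene-based benzannulation with an ynol ether produces this pattern directly. One irradiation performs Wolff shift, (2+2) cycloaddition, 4π opening and 6π closure and delivers the 3-unsubstituted depside with the two oxygens already differentiated. C3 is then formylated and oxidised, and a single hydrogenolysis finishes.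

Key step: step 9

Numbering used: ring A has the depside carbonyl on C1, OH on C2, CO2H on C3, OMe on C4, H on C5, CH3 on C6; ring B has CO2H on C1', OH on C2', CH3 on C3', the ester oxygen on C4', H on C5', CH3 on C6'.

Assumption (chemistry): the C2' hydroxyl of ring B is carried free, because it is hydrogen-bonded to the ring B ester and doubly ortho-substituted, the same kind of chelated phenol that the key step must in any case leave untouched on ring A.

Step 1
Reactants: 1 methyl 2,4-dihydroxy-3,6-dimethylbenzoate
Product: 2 2,4-dihydroxy-3,6-dimethylbenzoic acid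
Conditions: conc. H2SO4, 0 °C to rt; then ice–water
Reagents that add atoms: water, O
Why: In concentrated H2SO4 this doubly ortho-substituted, electron-rich benzoate should cleave by the unimolecular acyl–oxygen pathway (AAC1 ester hydrolysis) typical of hindered benzoates, and the cold quench should return the acid without the heating that would cause decarboxylation.

Step 2
Reactants: 2 2,4-dihydroxy-3,6-dimethylbenzoic acid
Product: 3 benzyl 2,4-dihydroxy-3,6-dimethylbenzoate
Conditions: BnBr, KHCO3, DMF, rt
Reagents that add atoms: benzyl bromide, BrCc1ccccc1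
Why: KHCO3 deprotonates only the carboxylic acid, so SN2 O-alkylation of the carboxylate should give the benzyl ester and leave both phenols free.

Step 3
Reactants: 4 butane-2,3-dione (3 equiv); 5 tert-butyl (triphenylphosphoranylidene)acetate
Product: 6 tert-butyl (2E)-3-methyl-4-oxopent-2-enoate
Conditions: CH2Cl2, rt
Reagents that add atoms: none
Why: Wittig olefination of one carbonyl of the symmetrical diketone by the stabilised ylide should give the trisubstituted enoate with the ester trans to the acetyl group (E), the excess of diketone suppressing double olefination.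

Step 4
Reactants: 6 tert-butyl (2E)-3-methyl-4-oxopent-2-enoate
Product: 7 (2E)-3-methyl-4-oxopent-2-enoic acid
Conditions: CF3CO2H, CH2Cl2, rt
Reagents that add atoms: none
Why: Acidolysis of the tert-butyl ester through the tert-butyl cation should free the acid at room temperature without disturbing the alkene geometry.

Step 5
Reactants: 3 benzyl 2,4-dihydroxy-3,6-dimethylbenzoate; 7 (2E)-3-methyl-4-oxopent-2-enoic acid
Product: 8 benzyl 2-hydroxy-3,6-dimethyl-4-{[(2E)-3-methyl-4-oxopent-2-enoyl]oxy}benzoate
Conditions: DCC, DMAP (cat.), CH2Cl2, 0 °C to rt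
Reagents that add atoms: none
Why: Steglich esterification should acylate only the C4' hydroxyl of ring B, because the C2' hydroxyl is hydrogen-bonded to the benzyl ester and flanked by two ortho substituents.

Step 6
Reactants: 8 benzyl 2-hydroxy-3,6-dimethyl-4-{[(2E)-3-methyl-4-oxopent-2-enoyl]oxy}benzoate
Product: 10 benzyl 2-hydroxy-3,6-dimethyl-4-{[(2E)-7,7,7-trifluoro-3-methyl-4,6-dioxohept-2-enoyl]oxy}benzoate, via dilithium dienolate 9 (not isolated)
Conditions: LiN(SiMe3)2 (2.2 equiv), THF, −78 °C (8 added to the base); CF3CO2CH2CF3, −78 °C; dilute aq. HCl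
Reagents that add atoms: 2,2,2-trifluoroethyl trifluoroacetate, O=C(OCC(F)(F)F)C(F)(F)F
Why: After the first equivalent of base has taken the phenolic proton, kinetic deprotonation of the methyl ketone and Claisen-type C-trifluoroacetylation of the enolate should activate the terminal carbon for diazo transfer, the E alkene keeping the enolate carbon out of reach of the aryl ester carbonyl.

Step 7
Reactants: 10 benzyl 2-hydroxy-3,6-dimethyl-4-{[(2E)-7,7,7-trifluoro-3-methyl-4,6-dioxohept-2-enoyl]oxy}benzoate
Product: 11 benzyl 4-{[(2E)-5-diazo-3-methyl-4-oxopent-2-enoyl]oxy}-2-hydroxy-3,6-dimethylbenzoate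
Conditions: MeSO2N3, Et3N, H2O (1 equiv), MeCN, rt; chromatography without alkaline wash
Reagents that add atoms: methanesulfonyl azide, CS(=O)(=O)N=[N+]=[N-]
Why: Regitz-type deacylative (detrifluoroacetylative) diazo transfer should place N2 on the activated methylene and expel the trifluoroacetyl group, which gives the diazomethyl ketone without exposing the electron-poor alkene to diazomethane, a dipole that would add across it.

Step 8
Reactants: 12 2-chloro-1,1-dimethoxyethane
Product: 15 methoxyacetylene, via 1-chloro-2-methoxyethene 13 (not isolated), via sodium methoxyacetylide 14 (not isolated)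
Conditions: NaNH2 (3 equiv), liquid NH3, −33 °C; then cold aq. NaCl, −70 °C to rt, distilled into a cold trap
Reagents that add atoms: none
Why: Two successive base-induced β-eliminations (methanol, then HCl) should give the acetylide, which is protonated on quenching, the standard preparation of 1-alkoxyalkynes from chloroacetaldehyde acetals.

Step 9
Reactants: 11 benzyl 4-{[(2E)-5-diazo-3-methyl-4-oxopent-2-enoyl]oxy}-2-hydroxy-3,6-dimethylbenzoate; 15 methoxyacetylene (3–5 equiv)
Product: 20 benzyl 2-hydroxy-4-[(2-hydroxy-4-methoxy-6-methylbenzoyl)oxy]-3,6-dimethylbenzoate, via vinylketene 16 (not isolated), via cyclobutenone 17 (not isolated), via dienylketene 18 (not isolated), via cyclohexadienone 19 (not isolated)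
Conditions: ClCH2CH2Cl, hν (medium-pressure Hg lamp, Pyrex filter, >300 nm), 0–10 °C, sealed vessel; then 80 °C
Reagents that add atoms: none
Why: Irradiation expels N2 and the alkenyl group migrates in a photochemical Wolff rearrangement (C5–C6) to give vinylketene 16, which adds methoxyacetylene in a (2+2) cycloaddition to cyclobutenone 17 (C2–C3 and C4–C5). Warming opens 17 by 4π electrocyclic ring opening to dienylketene 18, and ring A is closed by a 6π disrotatory electrocyclisation between C1 and C2 to dienone 19, which enolises to the phenol. The closest known reaction type is the Danheiser benzannulation in its diazoketone (photochemical Wolff) form with alkoxyalkynes. No stereocentre survives, since the sp3 carbons of 17 and 19 are formed racemic and are erased by ring opening and aromatisation. The regiochemistry needed, ketene carbonyl carbon to the unsubstituted alkyne carbon, is secured by the polarisation of the ynol ether (nucleophilic β-carbon), which sets the methoxyl meta to the new hydroxyl. The E alkene holds the aryloxycarbonyl group away from the ketene, which blocks oxa-6π closure to a 2-pyranone and leaves only hydrogen on the inside of the carbocyclic 6π closure, while light above 300 nm spares the aryl ester from photo-Fries rearrangement.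

Step 10
Reactants: 20 benzyl 2-hydroxy-4-[(2-hydroxy-4-methoxy-6-methylbenzoyl)oxy]-3,6-dimethylbenzoate
Product: 22 benzyl 4-[(3-formyl-2-hydroxy-4-methoxy-6-methylbenzoyl)oxy]-2-hydroxy-3,6-dimethylbenzoate, via hydroxymethyl depside 21 (not isolated)
Conditions: MgCl2, Et3N, (CH2O)n, MeCN, reflux; dilute aq. HCl
Reagents that add atoms: paraformaldehyde (as formaldehyde), C=O
Why: In this Casnati–Skattebøl ortho-formylation the magnesium phenoxide of ring A should deliver formaldehyde to its only free ortho position, C3, and the hydroxymethyl group is oxidised in the flask by hydride transfer to a second formaldehyde, while the ring B phenol has no free ortho position.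

Step 11
Reactants: 22 benzyl 4-[(3-formyl-2-hydroxy-4-methoxy-6-methylbenzoyl)oxy]-2-hydroxy-3,6-dimethylbenzoate
Product: 23 3-{[4-(benzyloxycarbonyl)-3-hydroxy-2,5-dimethylphenoxy]carbonyl}-2-hydroxy-6-methoxy-4-methylbenzoic acid
Conditions: NaClO2, NaH2PO4, 2-methyl-2-butene (excess), t-BuOH/THF/H2O, 0 °C to rt
Reagents that add atoms: sodium chlorite, [Na+].[O-]Cl=O
Why: Pinnick (Lindgren) oxidation should convert the aryl aldehyde into the acid by chlorous acid addition and fragmentation, the alkene scavenger removing HOCl before it can chlorinate the electron-rich rings.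

Step 12
Reactants: 23 3-{[4-(benzyloxycarbonyl)-3-hydroxy-2,5-dimethylphenoxy]carbonyl}-2-hydroxy-6-methoxy-4-methylbenzoic acid
Product: 24 squamatic acid
Conditions: H2 (1 atm), Pd/C, EtOAc, rt
Reagents that add atoms: none
Why: Hydrogenolysis of the benzyl ester over Pd/C should release the ring B acid under neutral conditions that leave the depside ester, the methyl ether and both o-hydroxy acid units intact.

Compound list
1 | methyl 2,4-dihydroxy-3,6-dimethylbenzoate | COC(=O)c1c(C)cc(O)c(C)c1O | starting material
2 | 2,4-dihydroxy-3,6-dimethylbenzoic acid | OC(=O)c1c(C)cc(O)c(C)c1O | intermediate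
3 | benzyl 2,4-dihydroxy-3,6-dimethylbenzoate (ring B phenol) | O=C(OCc1ccccc1)c1c(C)cc(O)c(C)c1O | intermediate
4 | butane-2,3-dione | CC(=O)C(C)=O | starting material
5 | tert-butyl (triphenylphosphoranylidene)acetate | CC(C)(C)OC(=O)C=P(c1ccccc1)(c1ccccc1)c1ccccc1 | starting material
6 | tert-butyl (2E)-3-methyl-4-oxopent-2-enoate | CC(=O)/C(C)=C/C(=O)OC(C)(C)C | intermediate
7 | (2E)-3-methyl-4-oxopent-2-enoic acid | CC(=O)/C(C)=C/C(=O)O | intermediate
8 | benzyl 2-hydroxy-3,6-dimethyl-4-{[(2E)-3-methyl-4-oxopent-2-enoyl]oxy}benzoate | CC(=O)/C(C)=C/C(=O)Oc1cc(C)c(C(=O)OCc2ccccc2)c(O)c1C | intermediate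
9 | dilithium dienolate of 8 (lithium C2' phenoxide and lithium 4-oxidopenta-2,4-dienoate, E; not isolated) | [Li+].[Li+].C=C([O-])/C(C)=C/C(=O)Oc1cc(C)c(C(=O)OCc2ccccc2)c([O-])c1C | intermediate
10 | benzyl 2-hydroxy-3,6-dimethyl-4-{[(2E)-7,7,7-trifluoro-3-methyl-4,6-dioxohept-2-enoyl]oxy}benzoate (drawn as the diketone; largely enolised) | O=C(CC(=O)/C(C)=C/C(=O)Oc1cc(C)c(C(=O)OCc2ccccc2)c(O)c1C)C(F)(F)F | intermediate
11 | benzyl 4-{[(2E)-5-diazo-3-methyl-4-oxopent-2-enoyl]oxy}-2-hydroxy-3,6-dimethylbenzoate (key-step precursor) | [N-]=[N+]=CC(=O)/C(C)=C/C(=O)Oc1cc(C)c(C(=O)OCc2ccccc2)c(O)c1C | intermediate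
12 | 2-chloro-1,1-dimethoxyethane (chloroacetaldehyde dimethyl acetal) | COC(CCl)OC | starting material
13 | 1-chloro-2-methoxyethene (either alkene geometry; not isolated) | COC=CCl | intermediate
14 | sodium methoxyacetylide (not isolated) | [Na+].[C-]#COC | intermediate
15 | methoxyacetylene | COC#C | intermediate
16 | vinylketene: benzyl 2-hydroxy-3,6-dimethyl-4-{[(2E)-3-methyl-5-oxopenta-2,4-dienoyl]oxy}benzoate (not isolated) | O=C=C/C(C)=C/C(=O)Oc1cc(C)c(C(=O)OCc2ccccc2)c(O)c1C | intermediate
17 | cyclobutenone: benzyl 2-hydroxy-4-{[(2E)-3-(2-methoxy-4-oxocyclobut-2-en-1-yl)but-2-enoyl]oxy}-3,6-dimethylbenzoate (racemic; not isolated) | COC1=CC(=O)C1/C(C)=C/C(=O)Oc2cc(C)c(C(=O)OCc3ccccc3)c(O)c2C | intermediate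
18 | dienylketene: benzyl 2-hydroxy-4-{[(2E,4E)-5-methoxy-3-methyl-7-oxohepta-2,4,6-trienoyl]oxy}-3,6-dimethylbenzoate (ketene arm and enoate arm cis on the central alkene; not isolated) | O=C=C/C(OC)=C\C(C)=C\C(=O)Oc1cc(C)c(C(=O)OCc2ccccc2)c(O)c1C | intermediate
19 | cyclohexadienone: benzyl 2-hydroxy-4-{[(4-methoxy-2-methyl-6-oxocyclohexa-2,4-dien-1-yl)carbonyl]oxy}-3,6-dimethylbenzoate (racemic; not isolated) | COC1=CC(=O)C(C(=O)Oc2cc(C)c(C(=O)OCc3ccccc3)c(O)c2C)C(C)=C1 | intermediate
20 | benzyl 2-hydroxy-4-[(2-hydroxy-4-methoxy-6-methylbenzoyl)oxy]-3,6-dimethylbenzoate (3-decarboxy depside, key-step product) | COc1cc(C)c(C(=O)Oc2cc(C)c(C(=O)OCc3ccccc3)c(O)c2C)c(O)c1 | intermediate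
21 | benzyl 2-hydroxy-4-{[2-hydroxy-3-(hydroxymethyl)-4-methoxy-6-methylbenzoyl]oxy}-3,6-dimethylbenzoate (not isolated) | COc1cc(C)c(C(=O)Oc2cc(C)c(C(=O)OCc3ccccc3)c(O)c2C)c(O)c1CO | intermediate
22 | benzyl 4-[(3-formyl-2-hydroxy-4-methoxy-6-methylbenzoyl)oxy]-2-hydroxy-3,6-dimethylbenzoate | COc1cc(C)c(C(=O)Oc2cc(C)c(C(=O)OCc3ccccc3)c(O)c2C)c(O)c1C=O | intermediate
23 | 3-{[4-(benzyloxycarbonyl)-3-hydroxy-2,5-dimethylphenoxy]carbonyl}-2-hydroxy-6-methoxy-4-methylbenzoic acid | COc1cc(C)c(C(=O)Oc2cc(C)c(C(=O)OCc3ccccc3)c(O)c2C)c(O)c1C(=O)O | intermediate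
24 | squamatic acid, 3-[(4-carboxy-3-hydroxy-2,5-dimethylphenoxy)carbonyl]-2-hydroxy-6-methoxy-4-methylbenzoic acid (no stereocentres) | COc1cc(C)c(C(=O)Oc2cc(C)c(C(=O)O)c(O)c2C)c(O)c1C(=O)O | target

Total step count: 12.
Longest linear sequence: 9 steps (1, 2, 5, 6, 7, 9, 10, 11, 12; the branch 3, 4, 5, 6, 7, 9, 10, 11, 12 is equally long).

Steps most likely to fail

1. Step 9 (benzannulation). The alkene may photoisomerise from E to Z before or after the Wolff shift, which would open oxa-6π closure of the ketene onto the ester carbonyl. The ketenes may also acylate a phenol instead of meeting the alkyne, the aryl ester may undergo photo-Fries rearrangement, or the volatile ynol ether may oligomerise before it is consumed. The fallback gives up the annulation and builds ring A separately; it sets out from ring B phenol 3 and comes back at 20, so steps 3 to 8 are dropped. Purchased methyl 2,4-dihydroxy-6-methylbenzoate F1 is O-methylated at its non-chelated C4 hydroxyl (MeI, K2CO3, acetone) to methyl 2-hydroxy-4-methoxy-6-methylbenzoate F2. Hydrolysis of F2 (aq. KOH, DMSO; cold acidification) gives 2-hydroxy-4-methoxy-6-methylbenzoic acid F3. F3 is condensed with 3 through its mixed anhydride ((CF3CO)2O, toluene, rt), a standard depside esterification that acylates the C4' hydroxyl and gives 20.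

2. Step 6 (enolate trifluoroacetylation). The lithium enolate may add in Michael fashion to enone not yet deprotonated, deprotonation may occur at the C3 methyl of the enoate, or lithium trifluoroethoxide may cleave the aryl ester. The fallback builds the diazo group without a strong base and without diazo transfer; it sets out from 8 and comes back at 11, bypassing 10. Soft enolisation of 8 (Me3SiOSO2CF3, Et3N, CH2Cl2, 0 °C) gives benzyl 3,6-dimethyl-4-{[(2E)-3-methyl-4-(trimethylsilyloxy)penta-2,4-dienoyl]oxy}-2-(trimethylsilyloxy)benzoate F4. Bromination of the silyl enol ether (N-bromosuccinimide, THF, −78 °C, aqueous work-up) gives benzyl 4-{[(2E)-5-bromo-3-methyl-4-oxopent-2-enoyl]oxy}-2-hydroxy-3,6-dimethylbenzoate F5. N-Alkylation of N,N'-ditosylhydrazine by F5 followed by double sulfinate elimination (DBU, THF, 0 °C) gives 11.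

3. Step 10 (formylation). Attack at C3 may be slow, because the position is flanked by two oxygen substituents and the phenoxide is deactivated by the C1 ester. Prolonged heating with Et3N and the methanol formed may then cleave the depside ester by transesterification. The fallback replaces the magnesium phenoxide–formaldehyde redox process by an electrophilic Rieche formylation; it sets out from 20 and comes back at 22. Cl2CHOMe and TiCl4 (CH2Cl2, −20 to 0 °C) should substitute ortho to the titanium-bound phenoxide at C3 to give benzyl 4-({3-[chloro(methoxy)methyl]-2-hydroxy-4-methoxy-6-methylbenzoyl}oxy)-2-hydroxy-3,6-dimethylbenzoate F6, which is hydrolysed on aqueous work-up to 22.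

Further compounds
F1 | step 9 | methyl 2,4-dihydroxy-6-methylbenzoate (purchased) | COC(=O)c1c(C)cc(O)cc1O
F2 | step 9 | methyl 2-hydroxy-4-methoxy-6-methylbenzoate | COC(=O)c1c(C)cc(OC)cc1O
F3 | step 9 | 2-hydroxy-4-methoxy-6-methylbenzoic acid | COc1cc(C)c(C(=O)O)c(O)c1
F4 | step 6 | benzyl 3,6-dimethyl-4-{[(2E)-3-methyl-4-(trimethylsilyloxy)penta-2,4-dienoyl]oxy}-2-(trimethylsilyloxy)benzoate | C=C(O[Si](C)(C)C)/C(C)=C/C(=O)Oc1cc(C)c(C(=O)OCc2ccccc2)c(O[Si](C)(C)C)c1C
F5 | step 6 | benzyl 4-{[(2E)-5-bromo-3-methyl-4-oxopent-2-enoyl]oxy}-2-hydroxy-3,6-dimethylbenzoate | BrCC(=O)/C(C)=C/C(=O)Oc1cc(C)c(C(=O)OCc2ccccc2)c(O)c1C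
F6 | step 10 | benzyl 4-({3-[chloro(methoxy)methyl]-2-hydroxy-4-methoxy-6-methylbenzoyl}oxy)-2-hydroxy-3,6-dimethylbenzoate | COc1cc(C)c(C(=O)Oc2cc(C)c(C(=O)OCc3ccccc3)c(O)c2C)c(O)c1C(Cl)OC
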